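(The numbers in the tables are calculated with made-up constants, noise included.)

A small charge of X, 0.0500 M, stands in the flask while an equal charge of E runs in over 20 h beside the base Z, and the question is how much E has reacted at 30 h.

| flask | E | X | Z | remark | time |
|---|---|---|---|---|---|
| violet | 0.050 M (fed, over 20 h) | 0.050 M | 0.038 M | run made earlier |  |
| teal | 0.050 M (fed, over 20 h) | 0.050 M | 0.12 M | run made earlier |  |
| alpha | 0.050 M (fed, over 20 h) | 0.0500 M | 0.170 M |  | 30 h |
| gamma | 0.050 M (fed, over 20 h) | 0.0500 M | 0.0750 M |  | 30 h |
| theta | 0.050 M (fed, over 20 h) | 0.0500 M | 0.110 M |  | 30 h |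

| run | time / h | E / % | D / % |
|---|---|---|---|
| violet | 1.00 | 5 | 0 |
| violet | 3.00 | 11 | 1 |
| violet | 6.00 | 25 | 3 |
| violet | 10.0 | 40 | 11 |
| violet | 12.0 | 47 | 15 |
| violet | 15.0 | 52 | 24 |
| violet | 20.0 | 66 | 31 |
| teal | 1.50 | 5 | 1 |
| teal | 2.50 | 10 | 3 |
| teal | 4.00 | 16 | 4 |
| teal | 6.00 | 27 | 8 |
| teal | 10.0 | 39 | 12 |
| teal | 15.0 | 53 | 23 |
| teal | 20.0 | 68 | 35 |

(scatter of a reading: 2 percentage points)

- percentages count the whole charge, also what has not yet gone in

- part of the E that has reacted at the end, alpha
- part of the E that has reacted at the end, gamma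
- part of the E that has reacted at the end, theta
- what raising the concentration of Z from its lowest to its highest value here does to the part of the E that has reacted (changes below 5 percentage points count as none) (it falls / it rises / no change)

Between the two runs Z goes from 0.038 M to 0.12 M, yet D at 20.0 h reads 31% and 35%, a gap of 4 percentage points against a scatter of 2 points per reading. A rate law without Z is therefore tried, although alpha lies beyond the span of these runs. Each D costs one X, so if X goes nowhere else, the share x of X left obeys d(−ln x)/dt = e/τ, where e is the unreacted E as a share of its charge. The readings of E at 10.0 h and at the end of the feed, averaged over both runs, give an area under e of 7.30 h. With mean D at 33.0%, this gives 18.2 h for τ, the pairing time: the second-order half-life of E and X mixed equally at charge strength.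

After the feed, e and x are both reckoned at 67.0%, so the reciprocal of e simply grows by elapsed time over τ. The tail of 10.0 h is shorter than τ, and their ratio of 0.549 lifts that reciprocal from 1.49 to 2.04. This reckoning gives 51.0% reacted in each flask.

The forecast gives the same figure: 51%, 51% and 51% for alpha, gamma and theta, and no change, taking Z as “presumably only a needed acid scavenger”.

The flasks give 52.6% for alpha, 51.5% for gamma and 52.1% for theta, a spread of 1.1 points across Z: no change.

    G + Z ⇌ J (K = 6900 L mol⁻¹, k = 100 L mol⁻¹ h⁻¹)
    G + Z ⇌ L, settled at all times (K = 29.0 L mol⁻¹)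
    E + X → G + D (k = 1.20 L mol⁻¹ h⁻¹)
    X + G ⇌ Q, settled at all times (K = 430 L mol⁻¹)

In gamma, with concentrations as charged, G has a half-life of 0.092 h by its forward step to J, while E has one of 12 h by its step with X. At 30.0 h gamma holds 2.09 × 10⁻⁴ M of G beside 0.0232 M of J. Over gamma's tail the reciprocal of e rises by 0.548, against the 0.549 reckoned with τ. Gamma holds 66.0% of E at 20.0 h; carried from there to a reading at 3.0 d, τ gives 77.1% reacted, and gamma read at that time stands at 77.2%.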